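The cyclohexane ring B carries, next to the azepine junction CH (C-7a), an ethyl-bearing CH (C-8) and the lactone O–CH (C-9) in a trans,trans array. With ethyl read as vinyl this is a homoallylic alcohol, so the C-8–C-9 bond is cut as a carbonyl-ene reaction. One operation closes ring B, forms that bond and sets both centres from C-7a alone. The precursor is a pyrrolo[1,2-a]azepine bearing an (E)-propenyl group on the junction carbon, a CH2CHO group on the neighbouring pyrrole β-carbon and the keto ester side chain, whose ketone deactivates the pyrrole. Ring D then follows by carbenoid C–H insertion and ring E by asymmetric ketone reduction.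

Key step: step 12

Remark: rings are lettered A (pyrrole), B (cyclohexane), C (azepine), D (fused lactone), E (pendant lactone); tricyclic compounds are numbered as azepino[3,2,1-hi]indoles (C-1, C-2 pyrrole carbons; N-3; C-4 to C-7 azepine CH2; C-7a junction CH; C-8 to C-10 ring B); (S)-but-3-yn-2-ol and imide 9 are assumed to be purchased enantiopure.

Step 1
Reactants: 1 pyrrole; 2 1,4-dibromobutane
Product: 3 1-(4-bromobutyl)-1H-pyrrole
Conditions: KOH (powdered), DMSO, rt; 2 in fourfold excess
Reagents that add atoms: none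
Why: N-alkylation (SN2) of potassium pyrrolide in DMSO is N-selective, and the excess of dibromide suppresses double substitution; no stereocentre is formed.

Step 2
Reactants: 3 1-(4-bromobutyl)-1H-pyrrole; 4 (S)-but-3-yn-2-ol
Product: 5 (S)-8-(1H-pyrrol-1-yl)oct-3-yn-2-ol
Conditions: 4, n-BuLi (2.1 equiv), THF, −78 → 0 °C; then DMPU, 3, −78 °C → rt
Reagents that add atoms: none
Why: Acetylide alkylation: the dilithio alkoxide-acetylide of 4 reacts at carbon with the primary bromide, and the carbinol centre, held as its alkoxide, is not touched.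

Step 3
Reactants: 5 (S)-8-(1H-pyrrol-1-yl)oct-3-yn-2-ol
Product: 6 (S,E)-8-(1H-pyrrol-1-yl)oct-3-en-2-ol
Conditions: NaAlH2(OCH2CH2OMe)2 (Red-Al), THF, 0 °C → rt; aq. KNaC4H4O6
Reagents that add atoms: none
Why: Alkoxide-directed trans-hydroalumination of a propargylic alcohol followed by protonolysis should give only the (E)-allylic alcohol, with the (S) centre unchanged.

Step 4
Reactants: 6 (S,E)-8-(1H-pyrrol-1-yl)oct-3-en-2-ol
Product: 7 methyl (S,E)-8-(1H-pyrrol-1-yl)oct-3-en-2-yl carbonate
Conditions: ClCO2Me, pyridine, CH2Cl2, 0 °C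
Reagents that add atoms: methyl chloroformate, COC(Cl)=O
Why: O-acylation with a chloroformate gives the allylic carbonate with retention, because the C–O bond of the stereocentre is not broken.

Step 5
Reactants: 7 methyl (S,E)-8-(1H-pyrrol-1-yl)oct-3-en-2-yl carbonate
Product: 8 (R,E)-9-(prop-1-en-1-yl)-6,7,8,9-tetrahydro-5H-pyrrolo[1,2-a]azepine
Conditions: Pd2(dba)3·CHCl3 (2.5 mol %), PPh3 (10 mol %), THF, 0.01 M, 40 °C
Reagents that add atoms: none
Why: Tsuji–Trost allylic alkylation run as an intramolecular Friedel–Crafts-type closure with 1,3-chirality transfer: palladium ionises the (S)-carbonate anti through the conformer free of allylic 1,3-strain to the syn,syn-π-allyl complex, and the pyrrole α-carbon attacks anti to palladium at the far terminus, the only one that gives a seven-membered ring, so the junction centre should come out (R) with an (E)-propenyl group.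

Step 6
Reactants: 9 (R)-4-benzyl-3-propanoyl-1,3-oxazolidin-2-one; 10 tert-butyl bromoacetate
Product: 11 tert-butyl (S)-4-[(R)-4-benzyl-2-oxo-1,3-oxazolidin-3-yl]-3-methyl-4-oxobutanoate
Conditions: NaN(SiMe3)2, THF, −78 °C; then 10, −78 → −40 °C
Reagents that add atoms: none
Why: Evans asymmetric alkylation: the chelated (Z)-sodium enolate is alkylated on the face away from the benzyl group, which with the (R)-auxiliary sets the (S) methyl-bearing centre.

Step 7
Reactants: 11 tert-butyl (S)-4-[(R)-4-benzyl-2-oxo-1,3-oxazolidin-3-yl]-3-methyl-4-oxobutanoate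
Product: 12 4-tert-butyl 1-methyl (S)-2-methylbutanedioate
Conditions: NaOMe (1.1 equiv), MeOH–THF, −20 → 0 °C, short time; AcOH
Reagents that add atoms: sodium methoxide, C[O-].[Na+]
Why: Methoxide cleavage of the N-acyloxazolidinone (exocyclic acyl substitution) gives the methyl ester and frees the auxiliary, while the tert-butyl ester is inert and the short cold exposure protects the α-centre.

Step 8
Reactants: 12 4-tert-butyl 1-methyl (S)-2-methylbutanedioate
Product: 14 methyl (S)-4-chloro-2-methyl-4-oxobutanoate, via half-ester acid 13 (not isolated)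
Conditions: SOCl2, CH2Cl2, rt; evaporation
Reagents that add atoms: thionyl chloride, ClS(Cl)=O
Why: Thionyl chloride converts tert-butyl esters, by HCl-mediated loss of the tert-butyl group and chlorination of the acid, into acid chlorides and leaves methyl esters alone, so the acyl donor is obtained as a single regioisomer whose stereocentre is not α to the acid chloride.

Step 9
Reactants: 8 (R,E)-9-(prop-1-en-1-yl)-6,7,8,9-tetrahydro-5H-pyrrolo[1,2-a]azepine; 14 methyl (S)-4-chloro-2-methyl-4-oxobutanoate
Product: 15 methyl (S)-2-methyl-4-oxo-4-[(R)-9-((E)-prop-1-en-1-yl)-6,7,8,9-tetrahydro-5H-pyrrolo[1,2-a]azepin-3-yl]butanoate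
Conditions: Me2AlCl (1.5 equiv), CH2Cl2, 0 °C; then 14, 0 °C → rt; 1 M HCl
Reagents that add atoms: none
Why: Friedel–Crafts acylation mediated by a dialkylaluminium chloride, which activates the acid chloride and removes HCl as methane, should occur at the only free α-position of the pyrrole (C-3) and spare the propenyl group and the junction centre.

Step 10
Reactants: 15 methyl (S)-2-methyl-4-oxo-4-[(R)-9-((E)-prop-1-en-1-yl)-6,7,8,9-tetrahydro-5H-pyrrolo[1,2-a]azepin-3-yl]butanoate
Product: 17 methyl (S)-4-[(R)-1-formyl-9-((E)-prop-1-en-1-yl)-6,7,8,9-tetrahydro-5H-pyrrolo[1,2-a]azepin-3-yl]-2-methyl-4-oxobutanoate, via iminium chloride 16 (not isolated)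
Conditions: POCl3, DMF, ClCH2CH2Cl, 0 → 50 °C; then aq. NaOAc, rt
Reagents that add atoms: N,N-dimethylformamide, CN(C)C=O; water, O
Why: Vilsmeier–Haack formylation: in a 2-acyl-5-alkylpyrrole the β-position remote from the ketone and next to the alkylated α-carbon (C-1) is the most electron-rich site, and hydrolysis of iminium salt 16 releases the aldehyde.

Step 11
Reactants: 17 methyl (S)-4-[(R)-1-formyl-9-((E)-prop-1-en-1-yl)-6,7,8,9-tetrahydro-5H-pyrrolo[1,2-a]azepin-3-yl]-2-methyl-4-oxobutanoate
Product: 19 methyl (S)-2-methyl-4-oxo-4-[(R)-1-(2-oxoethyl)-9-((E)-prop-1-en-1-yl)-6,7,8,9-tetrahydro-5H-pyrrolo[1,2-a]azepin-3-yl]butanoate, via enol ether 18 (not isolated)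
Conditions: Ph3P(CH2OMe)Cl (1.3 equiv), KN(SiMe3)2 (1.2 equiv), THF, −78 → 0 °C; then 2 M HCl, THF, rt; used at once
Reagents that add atoms: (methoxymethyl)triphenylphosphonium chloride, [Cl-].COC[P+](c1ccccc1)(c1ccccc1)c1ccccc1; water, O
Why: Wittig methoxymethylenation of the aldehyde (the pyrrolyl ketone, a vinylogous amide, is far less electrophilic) and acid hydrolysis of enol ether 18 give the one-carbon homologue; no stereocentre is formed and the slight deficit of base protects the existing ones.

Step 12
Reactants: 19 methyl (S)-2-methyl-4-oxo-4-[(R)-1-(2-oxoethyl)-9-((E)-prop-1-en-1-yl)-6,7,8,9-tetrahydro-5H-pyrrolo[1,2-a]azepin-3-yl]butanoate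
Product: 20 methyl (S)-4-[(7aR,8R,9R)-8-ethenyl-9-hydroxy-4,5,6,7,7a,8,9,10-octahydroazepino[3,2,1-hi]indol-2-yl]-2-methyl-4-oxobutanoate
Conditions: Me2AlCl (3 equiv), CH2Cl2, 0.02 M, −78 → −20 °C; 1 M HCl
Reagents that add atoms: none
Why: Me2AlCl binds the aldehyde oxygen (the excess saturates the more basic ketone and ester carbonyls) and the (E)-propenyl group reacts as the ene partner through a closed six-membered array: its carbon next to the junction (future C-8) bonds to the carbonyl carbon (future C-9) while a hydrogen of the methyl group passes to oxygen, leaving a vinyl group and an aluminium alkoxide. The closest known reaction type is the Lewis-acid-promoted intramolecular carbonyl-ene cyclisation of 6-alkenyl aldehydes to trans-2-alkenylcyclohexanols, as in citronellal to isopulegol. Ring B closes as a six-membered ring in the mode in which both π bonds, C=O and C=C, stay outside the new ring, through a chair-like arrangement. C-8 is controlled by the junction centre C-7a: the aldehyde can only arrive from the pyrrole side, and in the rotamer free of allylic strain the junction hydrogen, not the azepine CH2, eclipses the alkene, so the face that is attacked puts H-8 trans to H-7a; C-9 is controlled by the chair, in which the aluminium-bound oxygen sits equatorial and gauche to the alkene, as the hydrogen transfer demands, and so trans to the new vinyl group. The step needs ene closure to win over enolisation, Friedel–Crafts attack and chloride or methyl transfer; this is secured by the ketone, which deactivates the pyrrole and leaves free only the position next to itself, by the six-membered closure through the proximal alkene carbon, and by Me2AlCl at low temperature, a proton-scavenging Lewis acid that transfers methyl slowly.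

Step 13
Reactants: 20 methyl (S)-4-[(7aR,8R,9R)-8-ethenyl-9-hydroxy-4,5,6,7,7a,8,9,10-octahydroazepino[3,2,1-hi]indol-2-yl]-2-methyl-4-oxobutanoate
Product: 21 methyl (S)-4-[(7aR,8R,9R)-8-ethyl-9-hydroxy-4,5,6,7,7a,8,9,10-octahydroazepino[3,2,1-hi]indol-2-yl]-2-methyl-4-oxobutanoate
Conditions: H2 (1 atm), Pd/C, EtOAc, rt
Reagents that add atoms: none
Why: Heterogeneous catalytic hydrogenation reduces the monosubstituted alkene while the pyrrolyl ketone and the pyrrole ring are inert at 1 atm; removing the alkene now excludes cyclopropanation and allylic insertion in step 16.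

Step 14
Reactants: 21 methyl (S)-4-[(7aR,8R,9R)-8-ethyl-9-hydroxy-4,5,6,7,7a,8,9,10-octahydroazepino[3,2,1-hi]indol-2-yl]-2-methyl-4-oxobutanoate; 22 ethyl 2-methyl-3-oxobutanoate
Product: 23 (7aR,8R,9R)-8-ethyl-2-[(S)-4-methoxy-3-methyl-4-oxobutanoyl]-4,5,6,7,7a,8,9,10-octahydroazepino[3,2,1-hi]indol-9-yl 2-methyl-3-oxobutanoate (both epimers at the acetoacetate carbon)
Conditions: 22 (3 equiv), 4-(dimethylamino)pyridine (0.2 equiv), toluene, 110 °C, 4 Å sieves
Reagents that add atoms: none
Why: Transesterification of a β-keto ester through the thermally formed acylketene acylates a hindered secondary alcohol under neutral conditions with retention at C-9; the new epimeric centre is removed in the next step.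

Step 15
Reactants: 23 (7aR,8R,9R)-8-ethyl-2-[(S)-4-methoxy-3-methyl-4-oxobutanoyl]-4,5,6,7,7a,8,9,10-octahydroazepino[3,2,1-hi]indol-9-yl 2-methyl-3-oxobutanoate
Product: 24 (7aR,8R,9R)-8-ethyl-2-[(S)-4-methoxy-3-methyl-4-oxobutanoyl]-4,5,6,7,7a,8,9,10-octahydroazepino[3,2,1-hi]indol-9-yl 2-diazopropanoate
Conditions: 4-acetamidobenzenesulfonyl azide, DBU, MeCN, 0 °C → rt
Reagents that add atoms: 4-acetamidobenzenesulfonyl azide, CC(=O)Nc1ccc(cc1)S(=O)(=O)N=[N+]=[N-]
Why: Deacylative Regitz diazo transfer: the azide transfers N2 to the α-carbon and the acetyl group leaves as the N-acetylsulfonamide; only the 1,3-dicarbonyl position is acidic enough for DBU.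

Step 16
Reactants: 24 (7aR,8R,9R)-8-ethyl-2-[(S)-4-methoxy-3-methyl-4-oxobutanoyl]-4,5,6,7,7a,8,9,10-octahydroazepino[3,2,1-hi]indol-9-yl 2-diazopropanoate
Product: 25 keto ester of the tetracyclic lactone: 21 with O-9 and C-10 bridged by C(=O)–CH(CH3), ring D cis-fused (7aR,8R,9S,10R; lactone α-carbon R, methyl cis to the pyrrole)
Conditions: Rh2(O2CCMe3)4 (1 mol %), CH2Cl2, −40 → 0 °C, slow addition of 24
Reagents that add atoms: none
Why: Dirhodium-carbenoid 1,5-C–H insertion closing ring D as a γ-lactone: the pseudoaxial pyrrolylic C-10–H, cis to the ester oxygen, is the conjugatively activated and geometrically nearest bond and inserts with retention to give the cis fusion; the dirhodium unit should take the open convex face so that the methyl group ends endo, cis to the pyrrole; the bulky pivalate ligands and low temperature disfavour 1,2-hydride shift, and the ketone keeps the pyrrole from reacting with the carbenoid.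

Step 17
Reactants: 25 keto ester of the tetracyclic lactone
Product: 27 CNP0232452.6 (target), via hydroxy ester 26 (not isolated)
Conditions: (R)-1-methyl-3,3-diphenyl-tetrahydro-1H,3H-pyrrolo[1,2-c][1,3,2]oxazaborole ((R)-Me-CBS, 0.3 equiv), catecholborane, toluene, −78 → −40 °C; MeOH; then toluene, 60 °C
Reagents that add atoms: none
Why: Corey–Bakshi–Shibata reduction: the (R)-oxazaborolidine, with pyrrolyl as the large group, should deliver hydride to the ketone face that gives the (S) carbinol, and hydroxy ester 26 closes by intramolecular transesterification to the cis-disubstituted lactone E without touching the other centres.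

Compound list
1 | pyrrole | c1cc[nH]c1 | starting material
2 | 1,4-dibromobutane | BrCCCCBr | starting material
3 | 1-(4-bromobutyl)-1H-pyrrole | BrCCCCn1cccc1 | intermediate
4 | (S)-but-3-yn-2-ol | C[C@H](O)C#C | starting material
5 | (S)-8-(1H-pyrrol-1-yl)oct-3-yn-2-ol | C[C@H](O)C#CCCCCn1cccc1 | intermediate
6 | (S,E)-8-(1H-pyrrol-1-yl)oct-3-en-2-ol | C[C@H](O)/C=C/CCCCn1cccc1 | intermediate
7 | methyl (S,E)-8-(1H-pyrrol-1-yl)oct-3-en-2-yl carbonate | C[C@H](OC(=O)OC)/C=C/CCCCn1cccc1 | intermediate
8 | (R,E)-9-(prop-1-en-1-yl)-6,7,8,9-tetrahydro-5H-pyrrolo[1,2-a]azepine | C/C=C/[C@H]1CCCCn2cccc12 | intermediate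
9 | (R)-4-benzyl-3-propanoyl-1,3-oxazolidin-2-one | CCC(=O)N1[C@H](Cc2ccccc2)COC1=O | starting material
10 | tert-butyl bromoacetate | BrCC(=O)OC(C)(C)C | starting material
11 | tert-butyl (S)-4-[(R)-4-benzyl-2-oxo-1,3-oxazolidin-3-yl]-3-methyl-4-oxobutanoate | C[C@@H](CC(=O)OC(C)(C)C)C(=O)N1[C@H](Cc2ccccc2)COC1=O | intermediate
12 | 4-tert-butyl 1-methyl (S)-2-methylbutanedioate | COC(=O)[C@@H](C)CC(=O)OC(C)(C)C | intermediate
13 | (S)-4-methoxy-3-methyl-4-oxobutanoic acid | COC(=O)[C@@H](C)CC(=O)O | intermediate
14 | methyl (S)-4-chloro-2-methyl-4-oxobutanoate | COC(=O)[C@@H](C)CC(Cl)=O | intermediate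
15 | methyl (S)-2-methyl-4-oxo-4-[(R)-9-((E)-prop-1-en-1-yl)-6,7,8,9-tetrahydro-5H-pyrrolo[1,2-a]azepin-3-yl]butanoate | C/C=C/[C@H]1CCCCn2c(C(=O)C[C@H](C)C(=O)OC)ccc12 | intermediate
16 | N,N-dimethyliminium chloride of aldehyde 17 (C-1 CH=NMe2+) | C/C=C/[C@H]1CCCCn2c(C(=O)C[C@H](C)C(=O)OC)cc(C=[N+](C)C)c12.[Cl-] | intermediate
17 | methyl (S)-4-[(R)-1-formyl-9-((E)-prop-1-en-1-yl)-6,7,8,9-tetrahydro-5H-pyrrolo[1,2-a]azepin-3-yl]-2-methyl-4-oxobutanoate | C/C=C/[C@H]1CCCCn2c(C(=O)C[C@H](C)C(=O)OC)cc(C=O)c12 | intermediate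
18 | methyl (S)-4-[(R)-1-(2-methoxyethenyl)-9-((E)-prop-1-en-1-yl)-6,7,8,9-tetrahydro-5H-pyrrolo[1,2-a]azepin-3-yl]-2-methyl-4-oxobutanoate (E/Z at the enol ether) | C/C=C/[C@H]1CCCCn2c(C(=O)C[C@H](C)C(=O)OC)cc(C=COC)c12 | intermediate
19 | methyl (S)-2-methyl-4-oxo-4-[(R)-1-(2-oxoethyl)-9-((E)-prop-1-en-1-yl)-6,7,8,9-tetrahydro-5H-pyrrolo[1,2-a]azepin-3-yl]butanoate | C/C=C/[C@H]1CCCCn2c(C(=O)C[C@H](C)C(=O)OC)cc(CC=O)c12 | intermediate
20 | methyl (S)-4-[(7aR,8R,9R)-8-ethenyl-9-hydroxy-4,5,6,7,7a,8,9,10-octahydroazepino[3,2,1-hi]indol-2-yl]-2-methyl-4-oxobutanoate | C=C[C@H]1[C@H](O)Cc2cc(C(=O)C[C@H](C)C(=O)OC)n3c2[C@@H]1CCCC3 | intermediate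
21 | methyl (S)-4-[(7aR,8R,9R)-8-ethyl-9-hydroxy-4,5,6,7,7a,8,9,10-octahydroazepino[3,2,1-hi]indol-2-yl]-2-methyl-4-oxobutanoate | CC[C@H]1[C@H](O)Cc2cc(C(=O)C[C@H](C)C(=O)OC)n3c2[C@@H]1CCCC3 | intermediate
22 | ethyl 2-methyl-3-oxobutanoate | CCOC(=O)C(C)C(C)=O | starting material
23 | 2-methyl-3-oxobutanoate ester of 21 at O-9 | CC[C@H]1[C@H](OC(=O)C(C)C(C)=O)Cc2cc(C(=O)C[C@H](C)C(=O)OC)n3c2[C@@H]1CCCC3 | intermediate
24 | 2-diazopropanoate ester of 21 at O-9 | CC[C@H]1[C@H](OC(=O)C(C)=[N+]=[N-])Cc2cc(C(=O)C[C@H](C)C(=O)OC)n3c2[C@@H]1CCCC3 | intermediate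
25 | keto ester of the tetracyclic lactone (ring D closed, cis-fused, methyl cis to pyrrole) | CC[C@H]1[C@@H]2OC(=O)[C@H](C)[C@@H]2c2cc(C(=O)C[C@H](C)C(=O)OC)n3c2[C@@H]1CCCC3 | intermediate
26 | (S)-carbinol of 25 (γ-hydroxy methyl ester) | CC[C@H]1[C@@H]2OC(=O)[C@H](C)[C@@H]2c2cc([C@@H](O)C[C@H](C)C(=O)OC)n3c2[C@@H]1CCCC3 | intermediate
27 | CNP0232452.6 | CC[C@H]1[C@@H]2OC(=O)[C@H](C)[C@@H]2c2cc([C@@H]3C[C@H](C)C(=O)O3)n3c2[C@@H]1CCCC3 | target

Total steps: 17 (steps 6–8 make the acid chloride in a side branch). Longest linear sequence: 14 steps (1–5 and 9–17).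

Steps most likely to fail

Step 12. The propenyl group is a weak ene donor. Enolisation and self-condensation of the aldehyde, or capture of the developing cation by chloride instead of hydrogen transfer, may outrun ring closure, and facial selection at the carbonyl may be incomplete. Fallback: from 19, cross-metathesis with allyltrimethylsilane (second-generation Hoveyda–Grubbs catalyst, CH2Cl2, 40 °C) would replace the methyl end of the propenyl group by CH2SiMe3 and give methyl (S)-2-methyl-4-oxo-4-[(R)-1-(2-oxoethyl)-9-((E)-3-(trimethylsilyl)prop-1-en-1-yl)-6,7,8,9-tetrahydro-5H-pyrrolo[1,2-a]azepin-3-yl]butanoate F1. BF3·OEt2 in CH2Cl2 at −78 °C would then close ring B by an intramolecular Hosomi–Sakurai allylation, in which the same alkene carbon attacks the aldehyde and silicon, not hydrogen, is lost. The route is rejoined at 20.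

Step 16. The carbenoid may undergo 1,2-hydride shift to the acrylate, insert into the tertiary C-8–H bond, or insert into the pseudoequatorial C-10–H bond with the opposite ring fusion; control of the methyl-bearing centre rests on a steric argument only. Fallback without a carbenoid, from 21:
- Dess–Martin oxidation would give the ring-B 9-ketone F2.
- Its enolate, formed toward the pyrrolylic C-10 with KN(SiMe3)2, would be hydroxylated with 2-(phenylsulfonyl)-3-phenyloxaziridine to the 10-hydroxy-9-ketone F3.
- Base-mediated enediol isomerisation (DBU, CH2Cl2) would move the carbonyl into conjugation with the pyrrole and give the 9-hydroxy-10-ketone F4, hydroxyl equatorial and trans to ethyl.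
- Esterification with 2-(diethoxyphosphoryl)propanoic acid (EDC, 4-(dimethylamino)pyridine) would give the phosphonate ester F5.
- An intramolecular Horner–Wadsworth–Emmons reaction (LiCl, DBU, MeCN) would close the α-methyl butenolide F6.
- Hydrogenation (H2, Pd/C, EtOAc) from the face of H-9, away from ring B, would add both hydrogens cis to H-9 and rejoin the route at 25.

Step 5. Closure of a seven-membered ring by a neutral pyrrole is slow. This leaves time for β-hydride elimination to the diene, oligomerisation, and erosion of configuration by exchange between palladium centres or through the anti-methyl π-allyl isomer. Fallback: from the free alcohol 6, without the carbonate, a gold-catalysed dehydrative cyclisation (Ph3PAuCl/AgOTf, CH2Cl2, 4 Å sieves, rt) would add the pyrrole α-carbon to the gold-bound alkene anti to the metal and expel water anti to gold. This net syn displacement has no π-allyl intermediate and should transfer the (S) centre to the same (R) junction with an (E)-propenyl group. It rejoins the route at 8 without any new compound.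

Further compounds
F1 | step 12 | methyl (S)-2-methyl-4-oxo-4-[(R)-1-(2-oxoethyl)-9-((E)-3-(trimethylsilyl)prop-1-en-1-yl)-6,7,8,9-tetrahydro-5H-pyrrolo[1,2-a]azepin-3-yl]butanoate | C[Si](C)(C)C/C=C/[C@H]1CCCCn2c(C(=O)C[C@H](C)C(=O)OC)cc(CC=O)c12
F2 | step 16 | 9-ketone of 21 (7aR,8R) | CC[C@H]1C(=O)Cc2cc(C(=O)C[C@H](C)C(=O)OC)n3c2[C@@H]1CCCC3
F3 | step 16 | 10-hydroxy-9-ketone (either epimer at C-10) | CC[C@H]1C(=O)C(O)c2cc(C(=O)C[C@H](C)C(=O)OC)n3c2[C@@H]1CCCC3
F4 | step 16 | 9-hydroxy-10-ketone (7aR,8R,9S) | CC[C@H]1[C@H](O)C(=O)c2cc(C(=O)C[C@H](C)C(=O)OC)n3c2[C@@H]1CCCC3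
F5 | step 16 | 2-(diethoxyphosphoryl)propanoate ester of F4 at O-9 | CC[C@H]1[C@H](OC(=O)C(C)P(=O)(OCC)OCC)C(=O)c2cc(C(=O)C[C@H](C)C(=O)OC)n3c2[C@@H]1CCCC3
F6 | step 16 | α-methyl butenolide fused at C-9/C-10 | CC[C@H]1[C@@H]2OC(=O)C(C)=C2c2cc(C(=O)C[C@H](C)C(=O)OC)n3c2[C@@H]1CCCC3
F0 | step 5 | none | none
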